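Readings and results are simulated from invented constants, noise included.

Of each unit of substrate charged, this flask brings 0.700 of coupling partner, the limiting reagent, and 0.300 of protic impurity. I assume each impurity takes one partner. Partner charged less impurity charged, both as fractions of the substrate charge, I call the partner margin: 0.400.

| setting | north-west | west | flask |
|---|---|---|---|
| substrate | 0.56 M | 0.88 M | 0.40 M |
| coupling partner | 0.70 equiv | 0.70 equiv | 0.700 equiv |
| protic impurity | 0.12 M | 0.12 M | 0.120 M |
| free catalyst | 5 mol% | 5 mol% | 5 mol% |
| remark | run made earlier | run made earlier |  |

| run | time / min | target / % |
|---|---|---|
| north-west | 0.250 | 2.8 |
| north-west | 0.417 | 5.3 |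
| north-west | 0.833 | 12.5 |
| north-west | 1.50 | 22.1 |
| north-west | 3.00 | 39.0 |
| west | 0.667 | 11.3 |
| west | 1.33 | 23.0 |
| west | 2.00 | 33.4 |
| west | 2.50 | 40.7 |
| west | 3.00 | 46.4 |

(scatter of a reading: 0.3 percentage points)

* factor on the rate of making target when 30 % of the substrate are converted if free catalyst is charged twice over
* factor on the rate when 30 % of the substrate are converted if free catalyst is charged at 25 mol% instead

- the earlier runs were read with a standard deviation of 0.3 percentage points

The north-west run has a margin of 0.486 and the west run 0.564, so this flask is tighter than either. Late in the runs I read 0.113 /min of the charge for north-west and 0.130 /min for west. But catalyst, partner and substrate all rise together between them, so these readings don't give the order in catalyst.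

My first estimate takes the rate as proportional to free catalyst, giving a factor of two and a factor of 5.00. The objection is that partner at 30 % conversion isn't a fixed amount. Taking one partner per substrate converted, it stands near 0.100 of the substrate charge if the impurity has finished and near 0.400 if it hasn't begun. I assume the quench needs no catalyst, so I expect more catalyst to reach that conversion with more partner standing, and both factors to lie above the first estimate.

A second objection is that the early rise in the readings might mean a catalyst reservoir that bends the order below one. A chain of ordinary steps also rises early, though, so the rise doesn't prove a reservoir. I keep my estimate.

The forecast gives 1.5 and 2.5, and takes the early rates to suggest that “the catalyst settles into a resting equilibrium”. It stands below my first estimate.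

The simulation gives 2.35 and 6.53, above the forecast and above the first estimate.

    substrate + free catalyst → catalyst intermediate A (k = 1.00 /M/s)
    coupling partner + catalyst intermediate A → catalyst intermediate B (k = 0.820 /M/s)
    catalyst intermediate B → catalyst intermediate C (k = 0.110 /s)
    catalyst intermediate C → free catalyst + target (k = 0.330 /s)
    coupling partner + protic impurity → quenched reagent (k = 0.0610 /M/s)

Taking the quench of coupling partner by protic impurity out of the run lowers the apparent order in free catalyst at 30 % conversion from 1.3 to 1.0. In this flask at 2.50 min, with target at 29.7 % of the substrate charge, partner stands at 0.164 of that charge, above the 0.103 of margin less target, with impurity still at 26.4 % of its own charge. By 50.0 min partner is at 0 %, impurity is at 19.3 %, and margin plus that impurity comes to 0.458 of the substrate charge, with target at 45.8 %.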